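Time is nearly idle here, I reckon: the autumn run, which has this flask's equivalents of solid reagent, is flat from its first reading at 1.50 min, and the flask stands for 30 min, 20.0 times as long.

| setting | winter | summer | autumn | flask |
|---|---|---|---|---|
| left-handed substrate | 10 mM | 10 mM | 10 mM | 10 mM |
| right-handed substrate | 10 mM | 10 mM | 10 mM | 10 mM |
| solid reagent | 0.50 equiv | 2 equiv | 1 equiv | 1.00 equiv |
| catalyst | 5 mol% | 5 mol% | 7.5 mol% | 5 mol% |
| remark | run made earlier | run made earlier | run made earlier |  |
| time |  |  |  | 30 min |

| run | time / min | left-handed substrate / % | left-handed product / % | right-handed substrate / % |
|---|---|---|---|---|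
| winter | 1.33 | 28.5 | 23.6 | 46.4 |
| winter | 4.00 | 27.8 | 22.9 | 45.8 |
| winter | 6.00 | 26.0 | 23.0 | 45.0 |
| winter | 10.0 | 24.6 | 22.7 | 48.2 |
| winter | 15.0 | 25.8 | 22.8 | 46.6 |
| winter | 20.0 | 29.2 | 22.7 | 48.7 |
| summer | 1.33 | 0 | 51.0 | 11.2 |
| summer | 4.00 | 0.3 | 50.5 | 1.2 |
| summer | 6.00 | 0 | 50.9 | 2.7 |
| summer | 10.0 | 0 | 49.4 | 2.5 |
| summer | 15.0 | 0 | 50.2 | 1.1 |
| summer | 20.0 | 0 | 47.8 | 1.3 |
| autumn | 1.50 | 7.0 | 43.2 | 42.6 |
| autumn | 5.00 | 5.6 | 41.8 | 42.7 |
| autumn | 8.00 | 10.2 | 42.8 | 42.4 |
| autumn | 12.0 | 7.4 | 42.7 | 42.8 |
| autumn | 20.0 | 6.7 | 42.1 | 43.1 |

(readings scatter by 1 percentage point)

- catalyst is single-handed; left-handed substrate and right-handed substrate are mirror images of each other, charged as a racemate, each of them at the stated concentration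
- given per volume of solution although it is solid: solid reagent
- the numbers in the tables scatter by 1 percentage point (one standard deviation)
- at the start none of the solid reagent is in solution
- the reaction counts as stopped when no species that holds the left-handed substrate and right-handed substrate together changes by six tenths of a point or more over the second half of the time

- which holds at 30 min: what has brought the reaction to rest, or that it has not come to rest (for what has run out or reacted, a solid counts together with what of it has only dissolved) (the partner has run out first / all of the left-handed substrate has reacted / no working catalyst is left / it is still moving)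
- conversion of left-handed substrate and right-handed substrate together at 30 min
- amount of left-handed product at 30 min, in percent of the left-handed substrate and right-handed substrate together charged
- amount of right-handed substrate at 30 min, in percent of the left-handed substrate and right-handed substrate together charged

The ladder has three rungs. On the fastest, left-handed substrate reacts: in the summer run, at the flask's loading of 5 mol%, it reads 0% at 1.33 min, while right-handed substrate still reads 11.2%. On the next, right-handed substrate follows, down to 1.2% at 4.00 min. On the last, the summer readings scatter.

So I count partner, the limiting reagent. One equivalent pays for one charge of left-handed substrate, which gives this flask a budget of 50.0% conversion. The autumn run has the same budget. Its means are 42.5% left-handed product and 42.7% right-handed substrate, so it used 49.8%.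

The small thing is the leak, the partner spent on right-handed substrate. At this budget, each right-handed molecule that reacts leaves one left-handed molecule over, so product and right-handed substrate should read alike. I pool both means to 42.6%, which makes the leak 7.38%. This autumn reading gives the selectivity factor s, the logarithm of the fraction of left-handed substrate left divided by that of the fraction of right-handed substrate left: 12.0. I assume the lower loading keeps this split, so I commit to 42.6% for both.

The forecast says the partner has run out first, with conversion 50% (48% to 52%), left-handed product 42% and right-handed substrate 42%, since consumption “tracks the solid”.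

In the flask, the partner has run out first; conversion is 50.0%, left-handed product 42.8% and right-handed substrate 42.8%.

    partner + catalyst + left-handed substrate → catalyst + left-handed product (k = 3.40 × 10⁵ L² mol⁻² s⁻¹)
    partner + catalyst + right-handed substrate → catalyst + right-handed product (k = 27000 L² mol⁻² s⁻¹)
    solid reagent ⇌ partner, rate k3*(cs3 - [partner]) while solid is left; crystals form when [partner] > cs3 (solubility = 5.50 mM, k = 0.0730 s⁻¹)

The flask stops there because its solid reagent falls to 0% of its charge: with that level held, conversion reaches 100% instead of 50.0%. The flask's leak appears as 7.15% of right-handed product, against my 7.38%. A neighbour flask with 0.600 equiv of solid reagent has a budget of 30.0%. With s, a first pass that ignores the leak gives 3.68% of right-handed product, and a second pass that includes it gives 3.02%. That neighbour flask holds 2.99% of right-handed product and 27.0% of left-handed product.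

The data come from a simulation with made-up constants; the scatter is artificial.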